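The route disconnects the two C–O bonds of the vicinal diol formed by C5, the quaternary carbinol of the cyclopentenone ring, and C6, the first side-chain carbon, which lie next to the oxygenated C4 stereocentre. The key step exploits this C4–C5–C6 array: one syn dihydroxylation of an exocyclic C5=C6 alkene creates both C–O bonds and both new stereocentres, the E geometry fixing C6 relative to C5 and the C4 silyloxy group dictating the face. The precursor is the cross-conjugated (R,E)-4-silyloxy-5-pentadecylidenecyclopent-2-enone, made by aldol condensation of a 4-silyloxycyclopentenone with pentadecanal. Desilylation and acetylation of the two secondary hydroxyls complete the target.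

Key step: step 6

Numbering used below: ring C1 (C=O), C2=C3, C4 (oxygenated), C5 (quaternary in the target); C6 is the first side-chain carbon. The target is (4R,5S,6S) in this numbering.

Remark on the chemistry: the silyloxy enone needed for the aldol is the (S)-enantiomer. Its C4 descriptor becomes R in the dienone only because C5 outranks C3 once it is the alkylidene carbon; the spatial arrangement is unchanged.

Assumption: the enantiopure monoacetate 1 (the product of enzymatic hydrolysis of meso cis-3,5-diacetoxycyclopentene) is bought as such and supplies the one stereocentre that is kept.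

Step 1
Reactants: 1 (1R,4S)-4-hydroxycyclopent-2-en-1-yl acetate
Product: 2 (1R,4S)-4-[(tert-butyldimethylsilyl)oxy]cyclopent-2-en-1-yl acetate
Conditions: TBSCl, imidazole, DMF, 0 °C → rt
Reagents that add atoms: tert-butyldimethylsilyl chloride (TBSCl), CC(C)(C)[Si](C)(C)Cl
Why: Imidazole-promoted silylation of the free secondary allylic alcohol (Corey silylation) should proceed without touching the acetate or either stereocentre.

Step 2
Reactants: 2 (1R,4S)-4-[(tert-butyldimethylsilyl)oxy]cyclopent-2-en-1-yl acetate
Product: 3 (1R,4S)-4-[(tert-butyldimethylsilyl)oxy]cyclopent-2-en-1-ol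
Conditions: K2CO3 (cat.), MeOH, 0 °C → rt
Reagents that add atoms: none
Why: Base-catalysed transesterification (methanolysis) removes the acetate while the silyl ether is stable to carbonate in methanol, and no C–O bond at a stereocentre is broken.

Step 3
Reactants: 3 (1R,4S)-4-[(tert-butyldimethylsilyl)oxy]cyclopent-2-en-1-ol
Product: 4 (S)-4-[(tert-butyldimethylsilyl)oxy]cyclopent-2-en-1-one
Conditions: Dess–Martin periodinane, CH2Cl2, 0 °C → rt
Reagents that add atoms: none
Why: Dess–Martin oxidation converts the allylic alcohol into the enone under mild conditions, leaving the silyloxy-bearing carbon (now C4, S) untouched.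

Step 4
Reactants: 4 (S)-4-[(tert-butyldimethylsilyl)oxy]cyclopent-2-en-1-one; 5 pentadecanal
Product: 7 (4R,5S)-4-[(tert-butyldimethylsilyl)oxy]-5-(1-hydroxypentadecyl)cyclopent-2-en-1-one (4,5-trans; epimeric mixture at the carbinol carbon), via lithium enolate 6 (not isolated)
Conditions: LiN(iPr)2, THF, −78 °C; then 5, −78 °C; AcOH quench at −78 °C
Reagents that add atoms: none
Why: Kinetic deprotonation at C5 gives the cross-conjugated lithium enolate, which should persist at −78 °C because expulsion of silyloxide would generate an antiaromatic cyclopentadienone, and its aldol addition to the aldehyde is expected anti to the C4 silyloxy group; the configurations at C5 and at the carbinol carbon are irrelevant because both carbons become sp2 in step 5.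

Step 5
Reactants: 7 (4R,5S)-4-[(tert-butyldimethylsilyl)oxy]-5-(1-hydroxypentadecyl)cyclopent-2-en-1-one
Product: 9 (R,E)-4-[(tert-butyldimethylsilyl)oxy]-5-pentadecylidenecyclopent-2-en-1-one, via mesylate 8 (not isolated)
Conditions: MsCl, Et3N, CH2Cl2, −20 °C; then DBU, −20 → 0 °C
Reagents that add atoms: none
Why: Mesylation followed by base-induced E1cB elimination of the β-mesyloxy ketone lets both carbinol epimers converge through the enolate on the thermodynamically preferred E alkene (chain anti to the carbonyl), with C4 untouched.

Step 6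
Reactants: 9 (R,E)-4-[(tert-butyldimethylsilyl)oxy]-5-pentadecylidenecyclopent-2-en-1-one
Product: 11 (4R,5S)-4-[(tert-butyldimethylsilyl)oxy]-5-hydroxy-5-[(1S)-1-hydroxypentadecyl]cyclopent-2-en-1-one, via osmate ester 10 (not isolated)
Conditions: OsO4 (5 mol %), NMO (1.2 equiv), acetone/H2O (9:1), 0 °C → rt
Reagents that add atoms: OsO4, O=[Os](=O)(=O)=O (delivers both oxygens to the alkene); N-methylmorpholine N-oxide (NMO), C[N+]1([O-])CCOCC1, and water, O (both replenish the oxo ligands of the catalyst on turnover)
Why: OsO4 adds across the exocyclic C5=C6 bond in a concerted suprafacial [3+2] cycloaddition to give the hexavalent osmium glycolate 10, which NMO re-oxidises and water hydrolyses to the diol with release of the catalyst (Upjohn dihydroxylation). The closest known reaction type is the substrate-controlled OsO4 dihydroxylation of 2-alkylidene cycloalkanones and of allylic ethers, in which the reagent approaches anti to the allylic oxygen substituent. No ring of the product is closed; the only ring formed is the transient five-membered osmate ester. C5 is set by the C4 stereocentre, whose silyloxy group shields its own face so that both oxygens arrive from the opposite one and the C5 hydroxyl ends up trans to the C4 oxygen; C6 is set relative to C5 by the E geometry, since syn addition to that face of the E alkene can only give the 6S carbinol. The step needs site selectivity for C5=C6 over the ring C2=C3 bond and anti facial selectivity: the trisubstituted exocyclic alkene is the more electron-rich of the two enone double bonds and C2=C3 is inductively deactivated by the allylic silyloxy group, while the small excess of NMO and interruption once 9 is consumed should guard against tetraol formation. If the intrinsic bias needs reinforcement, (DHQ)2PHAL is the matched ligand by the Sharpless mnemonic.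

Step 7
Reactants: 11 (4R,5S)-4-[(tert-butyldimethylsilyl)oxy]-5-hydroxy-5-[(1S)-1-hydroxypentadecyl]cyclopent-2-en-1-one
Product: 12 (4R,5S)-4,5-dihydroxy-5-[(1S)-1-hydroxypentadecyl]cyclopent-2-en-1-one
Conditions: aq. HF (48 %), MeCN, 0 °C → rt
Reagents that add atoms: none
Why: Fluoride-mediated desilylation under acidic conditions avoids the retro-aldol and elimination pathways that a basic fluoride source could open on this β-hydroxy ketone, and no stereocentre is affected.

Step 8
Reactants: 12 (4R,5S)-4,5-dihydroxy-5-[(1S)-1-hydroxypentadecyl]cyclopent-2-en-1-one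
Product: 14 (1S)-1-[(1S,5R)-5-acetoxy-1-hydroxy-2-oxocyclopent-3-en-1-yl]pentadecyl acetate (target), via 4-O-monoacetate 13 (not isolated)
Conditions: Ac2O (2.5 equiv), pyridine, DMAP (5 mol %), CH2Cl2, 0 °C
Reagents that add atoms: acetic anhydride, CC(=O)OC(C)=O
Why: Nucleophile-catalysed acylation should acetylate the two secondary hydroxyls (the unhindered C4 one first) far faster than the hindered tertiary α-ketol hydroxyl at C5, and because C5 is quaternary the C4 acetate cannot be lost by enolisation–elimination; all three stereocentres are retained.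

Compound list
1 | (1R,4S)-4-hydroxycyclopent-2-en-1-yl acetate (also named (1S,4R)-cis-4-acetoxycyclopent-2-en-1-ol; acetoxy carbon R, hydroxy carbon S, cis) | CC(=O)O[C@@H]1C[C@H](O)C=C1 | starting material
2 | (1R,4S)-4-[(tert-butyldimethylsilyl)oxy]cyclopent-2-en-1-yl acetate | CC(=O)O[C@@H]1C[C@H](O[Si](C)(C)C(C)(C)C)C=C1 | intermediate
3 | (1R,4S)-4-[(tert-butyldimethylsilyl)oxy]cyclopent-2-en-1-ol | O[C@@H]1C[C@H](O[Si](C)(C)C(C)(C)C)C=C1 | intermediate
4 | (S)-4-[(tert-butyldimethylsilyl)oxy]cyclopent-2-en-1-one | O=C1C[C@H](O[Si](C)(C)C(C)(C)C)C=C1 | intermediate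
5 | pentadecanal | CCCCCCCCCCCCCCC=O | starting material
6 | lithium enolate of 4 (C1–O–Li, C1=C5, C2=C3; C4 unchanged) | [Li]OC1=C[C@H](O[Si](C)(C)C(C)(C)C)C=C1 | intermediate (not isolated)
7 | (4R,5S)-4-[(tert-butyldimethylsilyl)oxy]-5-(1-hydroxypentadecyl)cyclopent-2-en-1-one (4,5-trans; both carbinol epimers) | CCCCCCCCCCCCCCC(O)[C@@H]1C(=O)C=C[C@H]1O[Si](C)(C)C(C)(C)C | intermediate
8 | methanesulfonate of 7 at the side-chain carbinol (ring configuration as in 7) | CCCCCCCCCCCCCCC(OS(C)(=O)=O)[C@@H]1C(=O)C=C[C@H]1O[Si](C)(C)C(C)(C)C | intermediate (not isolated)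
9 | (R,E)-4-[(tert-butyldimethylsilyl)oxy]-5-pentadecylidenecyclopent-2-en-1-one | CCCCCCCCCCCCCC/C=C1/C(=O)C=C[C@H]1O[Si](C)(C)C(C)(C)C | intermediate
10 | cyclic hexavalent osmium glycolate (osmate ester) spanning O5 and O6, both oxygens anti to the C4 silyloxy group | CCCCCCCCCCCCCC[C@@H]1O[Os](=O)(=O)O[C@@]12C(=O)C=C[C@H]2O[Si](C)(C)C(C)(C)C | intermediate (not isolated)
11 | (4R,5S)-4-[(tert-butyldimethylsilyl)oxy]-5-hydroxy-5-[(1S)-1-hydroxypentadecyl]cyclopent-2-en-1-one | CCCCCCCCCCCCCC[C@H](O)[C@@]1(O)C(=O)C=C[C@H]1O[Si](C)(C)C(C)(C)C | intermediate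
12 | (4R,5S)-4,5-dihydroxy-5-[(1S)-1-hydroxypentadecyl]cyclopent-2-en-1-one | CCCCCCCCCCCCCC[C@H](O)[C@@]1(O)C(=O)C=C[C@H]1O | intermediate
13 | (1R,5S)-5-hydroxy-5-[(1S)-1-hydroxypentadecyl]-4-oxocyclopent-2-en-1-yl acetate (4-O-monoacetate) | CCCCCCCCCCCCCC[C@H](O)[C@@]1(O)C(=O)C=C[C@H]1OC(C)=O | intermediate (not isolated)
14 | (1S)-1-[(1S,5R)-5-acetoxy-1-hydroxy-2-oxocyclopent-3-en-1-yl]pentadecyl acetate | CCCCCCCCCCCCCC[C@H](OC(C)=O)[C@@]1(O)C(=O)C=C[C@H]1OC(C)=O | target

Total step count: 8 steps.
Longest linear sequence: 8 steps (from 1; pentadecanal 5 enters at step 4).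

Steps most likely to fail

Step 6. The two enone double bonds may not be discriminated well enough, turnover on the electron-poor dienone may be slow enough to allow over-oxidation, and facial selectivity may erode. The fallback removes the enone character before the oxidation and sets out from 9. Luche reduction (NaBH4, CeCl3·7H2O, MeOH, −78 °C), with hydride delivered anti to the silyloxy group, should give the cis dienol (1S,4R,Z)-4-[(tert-butyldimethylsilyl)oxy]-5-pentadecylidenecyclopent-2-en-1-ol F1. Its exocyclic alkene is now an ordinary electron-rich trisubstituted alkene flanked by two allylic oxygens on the same face, so OsO4/NMO dihydroxylation should occur there, anti to both, to give (1S,4R,5R)-4-[(tert-butyldimethylsilyl)oxy]-5-[(1S)-1-hydroxypentadecyl]cyclopent-2-ene-1,5-diol F2. MnO2 in CH2Cl2 then re-oxidises only the allylic C1 carbinol, and the route is rejoined at 11.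

Step 5. The E1cB elimination may lose E selectivity and deliver a mixture enriched in the Z alkene. The fallback replaces kinetic control by a separate thermodynamic equilibration and sets out from 7. After the elimination, the Z isomer (R,Z)-4-[(tert-butyldimethylsilyl)oxy]-5-pentadecylidenecyclopent-2-en-1-one F3 (alone or in the mixture) is treated with catalytic iodine in CH2Cl2 under visible light. Reversible iodine-atom addition–elimination should funnel it to the more stable E isomer, rejoining the route at 9.

Step 8. Acylation of the hindered C6 carbinol may stay incomplete, and forcing it may spill over to the tertiary C5 hydroxyl. The fallback reorders the end game so that the difficult acylation is done on the robust silyl ether, and sets out from 11. Ac2O, pyridine and DMAP at rt should acetylate the only secondary hydroxyl to give (1S)-1-[(1S,5R)-5-[(tert-butyldimethylsilyl)oxy]-1-hydroxy-2-oxocyclopent-3-en-1-yl]pentadecyl acetate F4. Aqueous HF in MeCN then removes the silyl group to give (1S)-1-[(1R,5R)-1,5-dihydroxy-2-oxocyclopent-3-en-1-yl]pentadecyl acetate F5 (the descriptor at the quaternary carbon changes by CIP ranking only). Brief treatment with Ac2O/pyridine at 0 °C acetylates the unhindered C4 hydroxyl and arrives at 14.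

Further compounds
F1 | step 6 | (1S,4R,Z)-4-[(tert-butyldimethylsilyl)oxy]-5-pentadecylidenecyclopent-2-en-1-ol | CCCCCCCCCCCCCC/C=C1/[C@@H](O)C=C[C@H]1O[Si](C)(C)C(C)(C)C
F2 | step 6 | (1S,4R,5R)-4-[(tert-butyldimethylsilyl)oxy]-5-[(1S)-1-hydroxypentadecyl]cyclopent-2-ene-1,5-diol | CCCCCCCCCCCCCC[C@H](O)[C@@]1(O)[C@@H](O)C=C[C@H]1O[Si](C)(C)C(C)(C)C
F3 | step 5 | (R,Z)-4-[(tert-butyldimethylsilyl)oxy]-5-pentadecylidenecyclopent-2-en-1-one | CCCCCCCCCCCCCC/C=C1\C(=O)C=C[C@H]1O[Si](C)(C)C(C)(C)C
F4 | step 8 | (1S)-1-[(1S,5R)-5-[(tert-butyldimethylsilyl)oxy]-1-hydroxy-2-oxocyclopent-3-en-1-yl]pentadecyl acetate | CCCCCCCCCCCCCC[C@H](OC(C)=O)[C@@]1(O)C(=O)C=C[C@H]1O[Si](C)(C)C(C)(C)C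
F5 | step 8 | (1S)-1-[(1R,5R)-1,5-dihydroxy-2-oxocyclopent-3-en-1-yl]pentadecyl acetate | CCCCCCCCCCCCCC[C@H](OC(C)=O)[C@@]1(O)C(=O)C=C[C@H]1O
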